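## Retrosynthetic overview

- The side-chain carbinol (S) is disconnected by a catalytic enantioselective Hosomi–Sakurai allylation of 3-methylbut-2-enal. The 2-substituted allylsilane comes from a C1 methyl ester and two Me3SiCH2 units (double addition, Peterson elimination).
- The strategy rests on the cyclohexane unit C1(OH)–C4(CH3)(Br)–C5(H)(Cl), in which the C1 oxygen is 1,4-cis to Br on C4 and 1,3-trans to Cl on C5. The C4–Br bond is traced back to a C1–O–C4 oxolane bridge (7-oxabicyclo[2.2.1]heptane), opened by bromide with retention through a C4/C5 chloronium ion.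
- The bridge and the C5–Cl bond come from anti chloroetherification of methyl (R)-1-hydroxy-4-methylcyclohex-3-ene-1-carboxylate. The cyclohexene comes from an enantioselective Diels–Alder reaction of isoprene with 2-(benzoyloxy)acrolein.
- Ring order: the cyclohexene is formed first (Diels–Alder), then the oxolane bridge is closed (chloroetherification) and reopened (key step). No further ring is formed.

Key step: step 8

Remark: ring atoms are numbered C1 (carbinol carbon), C4 (C–CH3/Br) and C5 (CHCl); the antipode of each chiral catalyst is assumed to be selectable for the required sense of induction; and the allylation is expected to deliver the new carbinol as its trimethylsilyl ether (silyl transfer turns the catalyst over), so the penultimate compound is carried as the bis-silyl ether.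

## Route

Step 1
Reactants: 1 2,2-dimethyl-1,3-dioxan-5-one; 2 benzoyl chloride
Product: 4 2,2-dimethyl-4H-1,3-dioxin-5-yl benzoate, via potassium dioxinolate 3 (not isolated)
Conditions: KN(SiMe3)2, THF, −78 °C; then BzCl, −78 → 0 °C
Reagents that add atoms: benzoyl chloride (compound 2), O=C(Cl)c1ccccc1
Why: The potassium enolate of the dialkoxy ketone is a hard nucleophile that an acid chloride should acylate on oxygen (enol ester formation), which fixes the enol double bond inside the 4H-1,3-dioxin ring.

Step 2
Reactants: 4 2,2-dimethyl-4H-1,3-dioxin-5-yl benzoate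
Product: 5 2-(benzoyloxy)acrolein
Conditions: toluene, 110 °C, acetone distilled off; solution used at once
Reagents that add atoms: none
Why: 4H-1,3-Dioxins undergo thermal retro-hetero-Diels–Alder cycloreversion, and loss of acetone should unmask the 2-acyloxy enal, which tends to polymerise and is therefore not stored.

Step 3
Reactants: 5 2-(benzoyloxy)acrolein; 6 isoprene
Product: 7 (R)-1-formyl-4-methylcyclohex-3-en-1-yl benzoate
Conditions: 1,1'-binaphthyl-2,2'-diamine·1.9 Tf2NH (10 mol%, antipode selected for the R adduct), isoprene (excess), EtCN, −40 °C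
Reagents that add atoms: none
Why: Organocatalytic enantioselective Diels–Alder reaction in which the chiral primary ammonium salt activates the enal as an iminium ion, the 2-substituted diene adds with para regiochemistry, and the catalyst should shield one face of the dienophile so that the quaternary carbon C1 is set as R.

Step 4
Reactants: 7 (R)-1-formyl-4-methylcyclohex-3-en-1-yl benzoate
Product: 8 (R)-1-(benzoyloxy)-4-methylcyclohex-3-ene-1-carboxylic acid
Conditions: NaClO2, NaH2PO4, 2-methyl-2-butene (large excess), t-BuOH/H2O, 0 °C → rt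
Reagents that add atoms: sodium chlorite, [Na+].[O-]Cl=O
Why: Pinnick oxidation converts the non-enolisable aldehyde into the acid, while the sacrificial alkene traps hypochlorous acid so that the ring alkene should stay untouched.

Step 5
Reactants: 8 (R)-1-(benzoyloxy)-4-methylcyclohex-3-ene-1-carboxylic acid
Product: 9 methyl (R)-1-(benzoyloxy)-4-methylcyclohex-3-ene-1-carboxylate
Conditions: MeI, K2CO3, DMF, rt
Reagents that add atoms: iodomethane, CI
Why: SN2 O-alkylation of the carboxylate is insensitive to the hindrance at the quaternary carbon and leaves the benzoate and the alkene alone.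

Step 6
Reactants: 9 methyl (R)-1-(benzoyloxy)-4-methylcyclohex-3-ene-1-carboxylate
Product: 10 methyl (R)-1-hydroxy-4-methylcyclohex-3-ene-1-carboxylate
Conditions: K2CO3 (0.2 equiv), MeOH, rt
Reagents that add atoms: none
Why: Base-catalysed transesterification should remove the activated benzoate as methyl benzoate, exchange at the methyl ester being degenerate in methanol and the quaternary stereocentre not being epimerisable.

Step 7
Reactants: 10 methyl (R)-1-hydroxy-4-methylcyclohex-3-ene-1-carboxylate; 11 1,3-dichloro-5,5-dimethylhydantoin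
Product: 12 methyl (1R,3S,4S)-3-chloro-4-methyl-7-oxabicyclo[2.2.1]heptane-1-carboxylate (3-endo-chloro)
Conditions: DCDMH (1.1 equiv), Ph3P=S (10 mol%), CH2Cl2, −40 °C, dark
Reagents that add atoms: 1,3-dichloro-5,5-dimethylhydantoin (compound 11), CC1(C)N(Cl)C(=O)N(Cl)C1=O
Why: Lewis-base-catalysed chloroetherification in which only a chloronium ion on the alkene face opposite the C1 hydroxyl can be captured intramolecularly, so that 5-exo attack of that hydroxyl at the tertiary carbon C4 should close the oxolane bridge with chlorine anti to oxygen (C1 thereby fixes C4 and C5), the cold non-nucleophilic medium being chosen to hold back ene-type allylic chlorination.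

Step 8
Reactants: 12 methyl (1R,3S,4S)-3-chloro-4-methyl-7-oxabicyclo[2.2.1]heptane-1-carboxylate; 13 bromotrimethylsilane
Product: 15 methyl (1R,3S,4S)-4-bromo-3-chloro-4-methyl-1-(trimethylsilyloxy)cyclohexane-1-carboxylate, via bridged chloronium bromide 14 (not isolated)
Conditions: TMSBr (3 equiv), ZnBr2 (10 mol%), CH2Cl2, −40 → 0 °C; pyridine, then cold aqueous NaHCO3
Reagents that add atoms: bromotrimethylsilane (compound 13), C[Si](C)(C)Br
Why: Proposed new method: TMSBr, assisted by ZnBr2, silylates the bridging oxygen, and the C4–O bond of the resulting oxonium ion should ionise with anchimeric help from the endo chlorine on C5, which lies close to antiperiplanar to that bond, so that the reverse of the chloroetherification gives chloronium ion 14 on the face opposite the oxygen, and bromide then opens 14 at the tertiary carbon C4 from the oxygen face. The closest known reaction types are the cleavage of cineole-type bridged tertiary ethers by halosilanes or acyl halides to tertiary halides and substitution with retention through neighbouring-halogen participation. No ring is closed, since the oxolane bridge of the 7-oxabicyclo[2.2.1]heptane is opened to the monocyclic cyclohexane, and relief of strain together with the poorly nucleophilic silyl ether oxygen should make the opening irreversible. The only centre that is touched is C4, which should keep its configuration by double inversion (chlorine displaces oxygen, bromide displaces chlorine), placing Br cis to the C1 oxygen and trans to Cl while C1 and C5 stay as they are. The step needs cleavage of C4–O and not of C1–O, which the ester on C1 secures by disfavouring a cation there, and it needs substitution with retention in place of proton loss, a free cation or a 1,2-chlorine shift, which the anti-disposed chlorine, the preference of bromide for the tertiary terminus of the chloronium ion, an excess of bromide and low temperature should secure.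

Step 9
Reactants: 15 methyl (1R,3S,4S)-4-bromo-3-chloro-4-methyl-1-(trimethylsilyloxy)cyclohexane-1-carboxylate; 16 (trimethylsilyl)methylmagnesium chloride
Product: 18 2-[(1R,3S,4S)-4-bromo-3-chloro-4-methyl-1-(trimethylsilyloxy)cyclohexyl]-1,3-bis(trimethylsilyl)propan-2-ol, via silylmethyl ketone 17 (not isolated)
Conditions: Me3SiCH2MgCl (4 equiv), anhydrous CeCl3 (4 equiv), THF, −78 → 0 °C; saturated aqueous NH4Cl; crude carried on
Reagents that add atoms: (trimethylsilyl)methylmagnesium chloride (compound 16), C[Si](C)(C)C[Mg]Cl
Why: Double addition of the weakly basic organocerium reagent to the ester, in which cerium should suppress both enolisation of the intermediate silylmethyl ketone and E2 loss of HBr from the tertiary bromide, so that the bis(silylmethyl) carbinol forms with the halogens and the silyl ether intact.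

Step 10
Reactants: 18 2-[(1R,3S,4S)-4-bromo-3-chloro-4-methyl-1-(trimethylsilyloxy)cyclohexyl]-1,3-bis(trimethylsilyl)propan-2-ol
Product: 19 {2-[(1R,3S,4S)-4-bromo-3-chloro-4-methyl-1-(trimethylsilyloxy)cyclohexyl]prop-2-en-1-yl}trimethylsilane
Conditions: SiO2, CH2Cl2, rt
Reagents that add atoms: none
Why: Peterson elimination under mildly acidic conditions, in which the tertiary β-hydroxysilane should lose Me3SiOH readily to give the 1,1-disubstituted alkene that still carries one CH2SiMe3 group (the 2-substituted allylsilane) without ionising the ring halides.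

Step 11
Reactants: 19 {2-[(1R,3S,4S)-4-bromo-3-chloro-4-methyl-1-(trimethylsilyloxy)cyclohexyl]prop-2-en-1-yl}trimethylsilane; 20 3-methylbut-2-enal
Product: 21 (4S)-2-[(1R,3S,4S)-4-bromo-3-chloro-4-methyl-1-(trimethylsilyloxy)cyclohexyl]-6-methyl-4-(trimethylsilyloxy)hepta-1,5-diene
Conditions: acyloxyborane catalyst made in situ from 2-O-(2,6-diisopropoxybenzoyl)tartaric acid and BH3·THF (20 mol%, tartrate antipode selected for the S carbinol), EtCN, −78 °C; Et3N, then cold aqueous NaHCO3; crude carried on
Reagents that add atoms: none
Why: Catalytic enantioselective Hosomi–Sakurai allylation in which the chiral acyloxyborane activates the aldehyde for 1,2-attack by the terminal alkene carbon of the allylsilane, the released silyl group ends on the new alkoxide, and the catalyst should select the aldehyde face that leads to the S carbinol, any minor epimer being a diastereomer that can be removed after step 12.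

Step 12
Reactants: 21 (4S)-2-[(1R,3S,4S)-4-bromo-3-chloro-4-methyl-1-(trimethylsilyloxy)cyclohexyl]-6-methyl-4-(trimethylsilyloxy)hepta-1,5-diene
Product: 22 (1R,3S,4S)-4-bromo-3-chloro-1-[(4S)-4-hydroxy-6-methylhepta-1,5-dien-2-yl]-4-methylcyclohexan-1-ol (CNP0365435.1)
Conditions: Bu4NF, AcOH (1:1), THF, 0 °C → rt
Reagents that add atoms: none
Why: Fluoride-mediated cleavage of both trimethylsilyl ethers, with acetic acid buffering the medium so that neither E2 loss of HBr from the tertiary bromide nor acid ionisation of the allylic carbinol should take place.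

## Compound list

1 | 2,2-dimethyl-1,3-dioxan-5-one | CC1(C)OCC(=O)CO1 | starting material
2 | benzoyl chloride | O=C(Cl)c1ccccc1 | starting material
3 | potassium 2,2-dimethyl-4H-1,3-dioxin-5-olate | CC1(C)OCC([O-])=CO1.[K+] | intermediate
4 | 2,2-dimethyl-4H-1,3-dioxin-5-yl benzoate | CC1(C)OCC(OC(=O)c2ccccc2)=CO1 | intermediate
5 | 2-(benzoyloxy)acrolein | C=C(OC(=O)c1ccccc1)C=O | intermediate
6 | isoprene | C=CC(C)=C | starting material
7 | (R)-1-formyl-4-methylcyclohex-3-en-1-yl benzoate | O=C[C@@]1(OC(=O)c2ccccc2)CCC(C)=CC1 | intermediate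
8 | (R)-1-(benzoyloxy)-4-methylcyclohex-3-ene-1-carboxylic acid | OC(=O)[C@@]1(OC(=O)c2ccccc2)CCC(C)=CC1 | intermediate
9 | methyl (R)-1-(benzoyloxy)-4-methylcyclohex-3-ene-1-carboxylate | COC(=O)[C@@]1(OC(=O)c2ccccc2)CCC(C)=CC1 | intermediate
10 | methyl (R)-1-hydroxy-4-methylcyclohex-3-ene-1-carboxylate | COC(=O)[C@@]1(O)CCC(C)=CC1 | intermediate
11 | 1,3-dichloro-5,5-dimethylhydantoin | CC1(C)N(Cl)C(=O)N(Cl)C1=O | starting material
12 | methyl (1R,3S,4S)-3-chloro-4-methyl-7-oxabicyclo[2.2.1]heptane-1-carboxylate (3-endo-chloro) | COC(=O)[C@@]1(O2)CC[C@@]2(C)[C@@H](Cl)C1 | intermediate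
13 | bromotrimethylsilane | C[Si](C)(C)Br | starting material
14 | bridged C4/C5 chloronium bromide of the ring-opened C1 silyl ether (chlorine on the face opposite the C1 oxygen) | COC(=O)[C@@]1(O[Si](C)(C)C)CC[C@@]2(C)[Cl+][C@H]2C1.[Br-] | intermediate
15 | methyl (1R,3S,4S)-4-bromo-3-chloro-4-methyl-1-(trimethylsilyloxy)cyclohexane-1-carboxylate | COC(=O)[C@@]1(O[Si](C)(C)C)CC[C@](C)(Br)[C@@H](Cl)C1 | intermediate
16 | (trimethylsilyl)methylmagnesium chloride | C[Si](C)(C)C[Mg]Cl | starting material
17 | 1-[(1R,3S,4S)-4-bromo-3-chloro-4-methyl-1-(trimethylsilyloxy)cyclohexyl]-2-(trimethylsilyl)ethan-1-one | C[Si](C)(C)CC(=O)[C@@]1(O[Si](C)(C)C)CC[C@](C)(Br)[C@@H](Cl)C1 | intermediate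
18 | 2-[(1R,3S,4S)-4-bromo-3-chloro-4-methyl-1-(trimethylsilyloxy)cyclohexyl]-1,3-bis(trimethylsilyl)propan-2-ol | C[Si](C)(C)CC(O)(C[Si](C)(C)C)[C@@]1(O[Si](C)(C)C)CC[C@](C)(Br)[C@@H](Cl)C1 | intermediate
19 | {2-[(1R,3S,4S)-4-bromo-3-chloro-4-methyl-1-(trimethylsilyloxy)cyclohexyl]prop-2-en-1-yl}trimethylsilane | C=C(C[Si](C)(C)C)[C@@]1(O[Si](C)(C)C)CC[C@](C)(Br)[C@@H](Cl)C1 | intermediate
20 | 3-methylbut-2-enal | CC(C)=CC=O | starting material
21 | (4S)-2-[(1R,3S,4S)-4-bromo-3-chloro-4-methyl-1-(trimethylsilyloxy)cyclohexyl]-6-methyl-4-(trimethylsilyloxy)hepta-1,5-diene | C=C(C[C@H](O[Si](C)(C)C)C=C(C)C)[C@@]1(O[Si](C)(C)C)CC[C@](C)(Br)[C@@H](Cl)C1 | intermediate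
22 | (1R,3S,4S)-4-bromo-3-chloro-1-[(4S)-4-hydroxy-6-methylhepta-1,5-dien-2-yl]-4-methylcyclohexan-1-ol (CNP0365435.1) | C=C(C[C@H](O)C=C(C)C)[C@@]1(O)CC[C@](C)(Br)[C@@H](Cl)C1 | target

## Step count and risks

Total step count: 12. Longest linear sequence: 12 steps (from 1 to 22).

Steps most likely to fail:

1. Step 8 (bridged-ether opening). The ester-deactivated bridging oxygen may resist silylation, or the oxonium ion may ionise to a cation that chlorine does not bridge, so that proton loss to alkenes or attack on both faces erodes the outcome. The fallback uses known reaction types and avoids the bridged ether; it sets out from 9 and comes back at 15. Chlorohydrin formation on the benzoate-protected alkene (NCS, acetone/H2O, 0 °C; hydroxyl to the tertiary carbon, anti to chlorine) should give, after separation from the facial isomer, methyl (1R,3S,4S)-1-(benzoyloxy)-3-chloro-4-hydroxy-4-methylcyclohexane-1-carboxylate F1. The tertiary alcohol is then converted into the tertiary bromide with TMSBr in CH2Cl2 at low temperature. This is the classical substitution of a β-halo alcohol with retention through the anti halogen, and it should give methyl (1R,3S,4S)-1-(benzoyloxy)-4-bromo-3-chloro-4-methylcyclohexane-1-carboxylate F2, any C4 epimer being a separable diastereomer. Methanolysis of the benzoate (K2CO3, MeOH, 0 °C) gives methyl (1R,3S,4S)-4-bromo-3-chloro-1-hydroxy-4-methylcyclohexane-1-carboxylate F3, and silylation (TMSOTf, 2,6-lutidine, CH2Cl2, −78 °C) returns to 15.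

2. Step 7 (chloroetherification). Chlorenium transfer to the trisubstituted alkene may end in ene-type allylic chlorination or in uncyclised adducts, because the electron-poor tertiary hydroxyl has to reach C4 through a boat-like geometry. The fallback installs oxygen first and chlorine by inversion; it sets out from 10 and comes back at 12. Hydroxyl-directed epoxidation (VO(acac)2, t-BuOOH, toluene) should give methyl (1R,3R,6S)-3-hydroxy-6-methyl-7-oxabicyclo[4.1.0]heptane-3-carboxylate F4, with the epoxide cis to the hydroxyl. Acid-catalysed transannular opening at the tertiary epoxide carbon (camphorsulfonic acid, CH2Cl2), the way terpinen-4-ol epoxide is converted into the exo-hydroxy cineole, should give methyl (1R,3R,4S)-3-hydroxy-4-methyl-7-oxabicyclo[2.2.1]heptane-1-carboxylate F5 (3-exo-hydroxyl). Triflation (Tf2O, pyridine, −20 °C) gives methyl (1R,3R,4S)-4-methyl-3-(trifluoromethylsulfonyloxy)-7-oxabicyclo[2.2.1]heptane-1-carboxylate F6. SN2 displacement with Bu4NCl in MeCN inverts C3 and delivers the endo chloride 12; the triflate is chosen because endo attack on this skeleton is slow.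

3. Step 11 (enantioselective allylation). Turnover may be slow with the β,β-disubstituted enal and the bulky allylsilane, and facial selectivity at the aldehyde may be poor or protodesilylation may compete. The fallback sets the carbinol by reduction; it sets out from 19 and comes back at 22. An achiral Hosomi–Sakurai reaction with 20 (BF3·OEt2, CH2Cl2, −78 °C) should give 2-[(1R,3S,4S)-4-bromo-3-chloro-4-methyl-1-(trimethylsilyloxy)cyclohexyl]-6-methylhepta-1,5-dien-4-ol F7 as a mixture of carbinol epimers. Buffered Dess–Martin oxidation (NaHCO3, CH2Cl2, 0 °C) gives 2-[(1R,3S,4S)-4-bromo-3-chloro-4-methyl-1-(trimethylsilyloxy)cyclohexyl]-6-methylhepta-1,5-dien-4-one F8. CBS reduction (B-methyl oxazaborolidine from diphenylprolinol, antipode selected for S, catecholborane, toluene, −78 °C) gives (4S)-2-[(1R,3S,4S)-4-bromo-3-chloro-4-methyl-1-(trimethylsilyloxy)cyclohexyl]-6-methylhepta-1,5-dien-4-ol F9. The conditions of step 12 (Bu4NF, AcOH) then remove the C1 silyl group to give 22.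

Further compounds
F1 | step 8 | methyl (1R,3S,4S)-1-(benzoyloxy)-3-chloro-4-hydroxy-4-methylcyclohexane-1-carboxylate | COC(=O)[C@@]1(OC(=O)c2ccccc2)CC[C@](C)(O)[C@@H](Cl)C1
F2 | step 8 | methyl (1R,3S,4S)-1-(benzoyloxy)-4-bromo-3-chloro-4-methylcyclohexane-1-carboxylate | COC(=O)[C@@]1(OC(=O)c2ccccc2)CC[C@](C)(Br)[C@@H](Cl)C1
F3 | step 8 | methyl (1R,3S,4S)-4-bromo-3-chloro-1-hydroxy-4-methylcyclohexane-1-carboxylate | COC(=O)[C@@]1(O)CC[C@](C)(Br)[C@@H](Cl)C1
F4 | step 7 | methyl (1R,3R,6S)-3-hydroxy-6-methyl-7-oxabicyclo[4.1.0]heptane-3-carboxylate | COC(=O)[C@@]1(O)CC[C@]2(C)O[C@@H]2C1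
F5 | step 7 | methyl (1R,3R,4S)-3-hydroxy-4-methyl-7-oxabicyclo[2.2.1]heptane-1-carboxylate | COC(=O)[C@@]1(O2)CC[C@@]2(C)[C@H](O)C1
F6 | step 7 | methyl (1R,3R,4S)-4-methyl-3-(trifluoromethylsulfonyloxy)-7-oxabicyclo[2.2.1]heptane-1-carboxylate | COC(=O)[C@@]1(O2)CC[C@@]2(C)[C@H](OS(=O)(=O)C(F)(F)F)C1
F7 | step 11 | 2-[(1R,3S,4S)-4-bromo-3-chloro-4-methyl-1-(trimethylsilyloxy)cyclohexyl]-6-methylhepta-1,5-dien-4-ol (mixture of carbinol epimers) | C=C(CC(O)C=C(C)C)[C@@]1(O[Si](C)(C)C)CC[C@](C)(Br)[C@@H](Cl)C1
F8 | step 11 | 2-[(1R,3S,4S)-4-bromo-3-chloro-4-methyl-1-(trimethylsilyloxy)cyclohexyl]-6-methylhepta-1,5-dien-4-one | C=C(CC(=O)C=C(C)C)[C@@]1(O[Si](C)(C)C)CC[C@](C)(Br)[C@@H](Cl)C1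
F9 | step 11 | (4S)-2-[(1R,3S,4S)-4-bromo-3-chloro-4-methyl-1-(trimethylsilyloxy)cyclohexyl]-6-methylhepta-1,5-dien-4-ol | C=C(C[C@H](O)C=C(C)C)[C@@]1(O[Si](C)(C)C)CC[C@](C)(Br)[C@@H](Cl)C1
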